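In percentage points of the charge, the isomer of the product A stops early in both runs: its amount Q averages 28.4% in the maple run and 33.6% in the cedar run, over the readings from 0.667 min to 2.00 min. A quick number can therefore rest on how Q rises with catalyst.

the same everywhere: added ligand 100 mM
- maple: starting material 2 M; other conformer 1 equiv; catalyst 0.67 mol%; run made earlier
- cedar: starting material 2 M; other conformer 1 equiv; catalyst 1.5 mol%; run made earlier
- flask: starting material 2.0 M; other conformer 1.00 equiv; catalyst 1 mol%; time 6.0 min

| run | time / min | target / % | isomer of the product A / % |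
|---|---|---|---|
| maple | 0.250 | 52.4 | 23.2 |
| maple | 0.667 | 69.2 | 28.0 |
| maple | 1.33 | 71.0 | 28.6 |
| maple | 2.00 | 72.3 | 28.7 |
| maple | 3.00 | 68.3 | 28.1 |
| maple | 4.00 | 67.0 | 26.8 |
| cedar | 0.667 | 64.9 | 33.8 |
| cedar | 1.33 | 63.6 | 33.4 |
| cedar | 2.00 | 62.4 | 33.6 |
| cedar | 2.50 | 59.4 | 32.2 |
| cedar | 3.00 | 57.6 | 32.5 |
| cedar | 4.00 | 56.8 | 30.3 |

(scatter of a reading: 1 percentage point)

* share of target in target plus isomer of the product A at 0.15 s
* share of target in target plus isomer of the product A at 8.0 s
* share of target in target plus isomer of the product A at 6.0 min

g = (cedar Q − maple Q) / ln(cedar loading / maple loading) = 6.4 percentage points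

This g, the gain in Q per natural-log unit of catalyst loading, carries the maple run over to the flask:

Q = maple Q + g ln(flask loading / maple loading) = 31.0%

The share S of target in target plus isomer of the product A then comes in two rounds. With no loss from the pair, the first round gives:

S = 1 − Q = 69.0%

But the pair shrinks in the runs, and the flask at 6.0 min has the same loading times time as the cedar run at 4.00 min, where the pair U reads 87.1%. Putting that back in gives:

S = 1 − Q/U = 64.4%

The hunch, which is the forecast, stands higher at 68.5%, with 73% at 8.0 s and 81% at 0.15 s, on the ground that “More catalyst leaves less time for exchange”. This reckoning offers no number at 0.15 s or 8.0 s, which both lie before the first reading.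

The flask gives 31.4%, 65.0% and 66.5%.

    starting material + catalyst → catalyst + target (k = 17.1 M⁻¹ s⁻¹)
    catalyst + added ligand ⇌ idle complex (K = 23.0 M⁻¹, k = 20.6 M⁻¹ s⁻¹)
    starting material ⇌ other conformer (K = 0.104, k = 0.0983 s⁻¹)
    catalyst + other conformer → catalyst + isomer of the product A (k = 43.2 M⁻¹ s⁻¹)
    target + catalyst ⇌ isomer of the product B + catalyst, rate k5*[catalyst]*[target] forward; the back reaction follows from the equilibrium constant (K = 0.450, k = 0.0882 M⁻¹ s⁻¹)

With the step from catalyst + other conformer to catalyst + isomer of the product A struck out, the flask's share at 0.15 s reads 100%. The flask holds 30.0% of isomer of the product A at 6.00 min, against the reckoned 31.0%. Carried to the neighbouring flask with 4 mol% of catalyst, g gives 39.9%, and that flask holds 41.1% at 6.00 min.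

The data are simulated for an exercise; the scatter is artificial.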